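## Retrosynthetic overview

1. Target acid ⇐ methyl ester; the Z exocyclic alkene ⇐ chromium-catalysed 1,4-hydrogenation of a conjugated triene ⇐ Suzuki coupling of a bicyclic dienyl triflate (fragment A) with a dioxane alkenylboronate (fragment B).
2. Fragment A ⇐ 6-methoxy-1-tetralone: gem-dimethylation, Birch reduction, enol ether hydrolysis, enol triflate.
3. Fragment B: the 1,2-dioxane is closed by an intramolecular peroxy-Michael (oxa-Michael) addition of a hydroperoxy ketal onto an (E)-enoate (sets C3); C6 ⇐ axial allylation of the cyclic peroxycarbenium ion; C2 methyl ⇐ enolate alkylation.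
4. Ring order: both carbocycles come from the tetralone (aromatic ring reduced early); the dioxane is made in fragment B before the fragments are joined; no ring is formed after the coupling.

Assumption: the quinine-derived squaramide of step 8 is taken to deliver the peroxide oxygen to the Si face of C3 (giving 3S); if the sense proves opposite, its quinidine-derived pseudo-enantiomer is used.

## Route

**Fragment A**

Step 1
Reactants: 1 6-methoxy-3,4-dihydronaphthalen-1(2H)-one (6-methoxy-1-tetralone)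
Product: 2 6-methoxy-1-methyl-1,2,3,4-tetrahydronaphthalen-1-ol (racemic)
Conditions: MeMgBr, THF, 0 °C to rt; aq NH4Cl
Reagents that add atoms: methylmagnesium bromide, C[Mg]Br
Why: Grignard 1,2-addition to the aryl ketone gives the tertiary benzylic alcohol, whose stereocentre is removed in step 2.

Step 2
Reactants: 2 6-methoxy-1-methyl-1,2,3,4-tetrahydronaphthalen-1-ol
Product: 3 6-methoxy-1,1-dimethyl-1,2,3,4-tetrahydronaphthalene
Conditions: Me2Zn (2 equiv), TiCl4 (2 equiv), CH2Cl2, −40 to 0 °C (Me2TiCl2 formed in the flask)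
Reagents that add atoms: dimethylzinc, C[Zn]C
Why: SN1-type C-methylation: the titanium alkoxide ionises to the p-methoxy-stabilised tertiary benzylic cation, which takes a methyl group from the methyltitanium reagent.

Step 3
Reactants: 3 6-methoxy-1,1-dimethyl-1,2,3,4-tetrahydronaphthalene
Product: 4 6-methoxy-1,1-dimethyl-1,2,3,4,5,8-hexahydronaphthalene
Conditions: Li, NH3 (l), THF, tBuOH, −78 to −33 °C; NH4Cl
Reagents that add atoms: none
Why: Birch reduction of the anisole ring leaves the methoxy- and alkyl-bearing carbons sp2, giving the enol ether plus the tetrasubstituted ring-fusion alkene.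

Step 4
Reactants: 4 6-methoxy-1,1-dimethyl-1,2,3,4,5,8-hexahydronaphthalene
Product: 5 5,5-dimethyl-3,4,5,6,7,8-hexahydronaphthalen-2(1H)-one
Conditions: oxalic acid (cat.), MeOH/H2O, rt
Reagents that add atoms: water, O
Why: Mild acid hydrolysis of the enol ether gives the β,γ-unsaturated ketone without moving the tetrasubstituted alkene into conjugation.

Step 5
Reactants: 5 5,5-dimethyl-3,4,5,6,7,8-hexahydronaphthalen-2(1H)-one
Product: 7 5,5-dimethyl-3,4,5,6,7,8-hexahydronaphthalen-2-yl trifluoromethanesulfonate, via potassium dienolate 6 (not isolated)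
Conditions: KN(SiMe3)2, THF, −78 °C; PhNTf2, −78 to 0 °C; aq NH4Cl
Reagents that add atoms: N-phenylbis(trifluoromethanesulfonimide), O=S(=O)(N(c1ccccc1)S(=O)(=O)C(F)(F)F)C(F)(F)F
Why: Deprotonation at the doubly activated C1 (α to C=O and allylic) gives the linear dienolate, which is O-sulfonylated to the 2-triflyloxy-1,3-diene (enol triflate formation).

**Fragment B**

Step 6
Reactants: 8 2-methylhexa-1,5-diene; 9 methyl prop-2-enoate (methyl acrylate, 3 equiv)
Product: 10 methyl (2E)-6-methylhepta-2,6-dienoate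
Conditions: second-generation Grubbs catalyst RuCl2(=CHPh)(PCy3)(H2IMes) (2.5 mol %), CH2Cl2, 40 °C
Reagents that add atoms: none
Why: Olefin cross-metathesis of the monosubstituted alkene with the acrylate is E-selective, and the 1,1-disubstituted alkene does not take part.

Step 7
Reactants: 10 methyl (2E)-6-methylhepta-2,6-dienoate
Product: 11 methyl (2E)-6-hydroperoxy-6-methoxyhept-2-enoate (racemic at C6)
Conditions: O3 (1.0 equiv, Sudan red end point), CH2Cl2/MeOH 4:1, −78 °C; N2 purge, no reductant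
Reagents that add atoms: ozone, [O-][O+]=O; methanol, CO
Why: Chemoselective ozonolysis of the electron-rich 1,1-disubstituted alkene (the enoate is far slower); the Criegee carbonyl oxide is trapped by methanol as the hydroperoxy ketal, whose C6 configuration is erased in step 9.

Step 8
Reactants: 11 methyl (2E)-6-hydroperoxy-6-methoxyhept-2-enoate
Product: 12 methyl 2-[(3S)-6-methoxy-6-methyl-1,2-dioxan-3-yl]acetate (both C6 epimers)
Conditions: quinine-derived 3,5-bis(trifluoromethyl)phenyl squaramide (10 mol %), toluene, −20 °C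
Reagents that add atoms: none
Why: Intramolecular peroxy-Michael (oxa-Michael) addition, 6-exo-trig: the bifunctional catalyst deprotonates the hydroperoxide and hydrogen-bonds the enoate, delivering O to the Si face of C3 to set 3S.

Step 9
Reactants: 12 methyl 2-[(3S)-6-methoxy-6-methyl-1,2-dioxan-3-yl]acetate
Product: 14 methyl 2-[(3S,6R)-6-methyl-6-(prop-2-en-1-yl)-1,2-dioxan-3-yl]acetate, via peroxycarbenium ion 13 (not isolated)
Conditions: allyltrimethylsilane (3 equiv), TiCl4 (1.1 equiv), CH2Cl2, −78 °C; aq NaHCO3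
Reagents that add atoms: allyltrimethylsilane, C=CC[Si](C)(C)C
Why: Hosomi–Sakurai-type allylation: the allylsilane attacks the cyclic peroxycarbenium ion axially through a chair-like transition state with the C3 side chain equatorial, so the allyl group ends cis to the C3 side chain (6R here, 6S in the target).

Step 10
Reactants: 14 methyl 2-[(3S,6R)-6-methyl-6-(prop-2-en-1-yl)-1,2-dioxan-3-yl]acetate
Product: 16 methyl (2S)-2-[(3S,6R)-6-methyl-6-(prop-2-en-1-yl)-1,2-dioxan-3-yl]propanoate, via lithium enolate 15 (not isolated)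
Conditions: LiN(SiMe3)2 (1.1 equiv), THF, −78 °C, 5 min; MeI (5 equiv), DMPU, −78 °C; AcOH quench at −78 °C
Reagents that add atoms: iodomethane, CI
Why: Enolate C-alkylation: with H3 eclipsing the enolate, MeI enters anti to the ring oxygen O2 (the ring shields the other face), giving the 2,3-anti product 2S; low temperature and excess MeI are used to outrun fragmentation of the β-peroxy enolate.

Step 11
Reactants: 16 methyl (2S)-2-[(3S,6R)-6-methyl-6-(prop-2-en-1-yl)-1,2-dioxan-3-yl]propanoate
Product: 17 methyl (2S)-2-[(3S,6R)-6-methyl-6-[(2E)-3-(4,4,5,5-tetramethyl-1,3,2-dioxaborolan-2-yl)prop-2-en-1-yl]-1,2-dioxan-3-yl]propanoate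
Conditions: second-generation Grubbs catalyst RuCl2(=CHPh)(PCy3)(H2IMes) (5 mol %), CH2Cl2, 40 °C
Reagents that add atoms: 2-ethenyl-4,4,5,5-tetramethyl-1,3,2-dioxaborolane, C=CB1OC(C)(C)C(C)(C)O1
Why: Cross-metathesis with the vinylboronate gives the E-alkenylboronate; the dialkyl peroxide and the ester are inert to the ruthenium carbene.

**Coupling and end game**

Step 12
Reactants: 7 5,5-dimethyl-3,4,5,6,7,8-hexahydronaphthalen-2-yl trifluoromethanesulfonate; 17 the alkenylboronate
Product: 18 methyl (2S)-2-[(3S,6R)-6-[(2E)-3-(5,5-dimethyl-3,4,5,6,7,8-hexahydronaphthalen-2-yl)prop-2-en-1-yl]-6-methyl-1,2-dioxan-3-yl]propanoate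
Conditions: PdCl2(dppf) (5 mol %), K3PO4, THF/H2O 10:1, 40 °C
Reagents that add atoms: none
Why: Suzuki–Miyaura coupling of the alkenyl triflate with the alkenylboronate proceeds with retention at both sp2 carbons and gives the conjugated triene.

Step 13
Reactants: 18 the triene ester
Product: 19 methyl (2S)-2-[(3S,6S)-6-[(3Z)-3-(5,5-dimethyl-3,4,5,6,7,8-hexahydronaphthalen-2(1H)-ylidene)propyl]-6-methyl-1,2-dioxan-3-yl]propanoate
Conditions: (η6-naphthalene)Cr(CO)3 (20 mol %), H2 (4 atm), degassed THF, 25 °C, dark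
Reagents that add atoms: none
Why: Arene–Cr(CO)3-catalysed 1,4-hydrogenation: only the diene C1=C2–CH=CH with unhindered termini binds η4 in its s-cis form, H adds to C1 and to the chain CH, and the new C2=C bond keeps the cisoid geometry (chain cis to C1, Z); the ring diene with fully substituted termini and isolated alkenes are left alone.

Step 14
Reactants: 19 the methyl ester
Product: 20 (2S)-2-[(3S,6S)-6-[(3Z)-3-(5,5-dimethyl-3,4,5,6,7,8-hexahydronaphthalen-2(1H)-ylidene)propyl]-6-methyl-1,2-dioxan-3-yl]propanoic acid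
Conditions: LiOH, THF/MeOH/H2O, 0 °C to rt; 1 M HCl to pH 3
Reagents that add atoms: lithium hydroxide, [Li+].[OH-]
Why: Ester saponification under mild conditions that leave the dialkyl peroxide and the C2 stereocentre untouched.

## Compound list

1 | 6-methoxy-3,4-dihydronaphthalen-1(2H)-one | COc1ccc2c(c1)CCCC2=O | starting material
2 | 6-methoxy-1-methyl-1,2,3,4-tetrahydronaphthalen-1-ol (racemic) | COc1ccc2c(c1)CCCC2(C)O | intermediate
3 | 6-methoxy-1,1-dimethyl-1,2,3,4-tetrahydronaphthalene | COc1ccc2c(c1)CCCC2(C)C | intermediate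
4 | 6-methoxy-1,1-dimethyl-1,2,3,4,5,8-hexahydronaphthalene | COC1=CCC2=C(C1)CCCC2(C)C | intermediate
5 | 5,5-dimethyl-3,4,5,6,7,8-hexahydronaphthalen-2(1H)-one | O=C1CCC2=C(C1)CCCC2(C)C | intermediate
6 | potassium 5,5-dimethyl-3,4,5,6,7,8-hexahydronaphthalen-2-olate (dienolate, formed in the flask) | [K+].[O-]C1=CC2=C(CC1)C(C)(C)CCC2 | intermediate
7 | 5,5-dimethyl-3,4,5,6,7,8-hexahydronaphthalen-2-yl trifluoromethanesulfonate | FC(F)(F)S(=O)(=O)OC1=CC2=C(CC1)C(C)(C)CCC2 | intermediate
8 | 2-methylhexa-1,5-diene | C=C(C)CCC=C | starting material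
9 | methyl prop-2-enoate | C=CC(=O)OC | starting material
10 | methyl (2E)-6-methylhepta-2,6-dienoate | COC(=O)/C=C/CCC(C)=C | intermediate
11 | methyl (2E)-6-hydroperoxy-6-methoxyhept-2-enoate (racemic at C6) | COC(=O)/C=C/CCC(C)(OC)OO | intermediate
12 | methyl 2-[(3S)-6-methoxy-6-methyl-1,2-dioxan-3-yl]acetate (both C6 epimers) | COC(=O)C[C@@H]1CCC(C)(OC)OO1 | intermediate
13 | (3S)-3-(2-methoxy-2-oxoethyl)-6-methyl-1,2-dioxan-6-ylium (cyclic peroxycarbenium ion, formed in the flask) | COC(=O)C[C@@H]1CCC(C)=[O+]O1 | intermediate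
14 | methyl 2-[(3S,6R)-6-methyl-6-(prop-2-en-1-yl)-1,2-dioxan-3-yl]acetate | COC(=O)C[C@@H]1CC[C@](C)(CC=C)OO1 | intermediate
15 | lithium 1-methoxy-2-[(3S,6R)-6-methyl-6-(prop-2-en-1-yl)-1,2-dioxan-3-yl]ethen-1-olate (formed in the flask) | [Li+].[O-]C(OC)=C[C@@H]1CC[C@](C)(CC=C)OO1 | intermediate
16 | methyl (2S)-2-[(3S,6R)-6-methyl-6-(prop-2-en-1-yl)-1,2-dioxan-3-yl]propanoate | C[C@H](C(=O)OC)[C@@H]1CC[C@](C)(CC=C)OO1 | intermediate
17 | methyl (2S)-2-[(3S,6R)-6-methyl-6-[(2E)-3-(4,4,5,5-tetramethyl-1,3,2-dioxaborolan-2-yl)prop-2-en-1-yl]-1,2-dioxan-3-yl]propanoate | C[C@H](C(=O)OC)[C@@H]1CC[C@](C)(C/C=C/B2OC(C)(C)C(C)(C)O2)OO1 | intermediate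
18 | methyl (2S)-2-[(3S,6R)-6-[(2E)-3-(5,5-dimethyl-3,4,5,6,7,8-hexahydronaphthalen-2-yl)prop-2-en-1-yl]-6-methyl-1,2-dioxan-3-yl]propanoate | C[C@H](C(=O)OC)[C@@H]1CC[C@](C)(C/C=C/C2=CC3=C(CC2)C(C)(C)CCC3)OO1 | intermediate
19 | methyl (2S)-2-[(3S,6S)-6-[(3Z)-3-(5,5-dimethyl-3,4,5,6,7,8-hexahydronaphthalen-2(1H)-ylidene)propyl]-6-methyl-1,2-dioxan-3-yl]propanoate | C[C@H](C(=O)OC)[C@@H]1CC[C@](C)(CC/C=C2/CCC3=C(CCCC3(C)C)C2)OO1 | intermediate
20 | (2S)-2-[(3S,6S)-6-[(3Z)-3-(5,5-dimethyl-3,4,5,6,7,8-hexahydronaphthalen-2(1H)-ylidene)propyl]-6-methyl-1,2-dioxan-3-yl]propanoic acid | C[C@H](C(=O)O)[C@@H]1CC[C@](C)(CC/C=C2/CCC3=C(CCCC3(C)C)C2)OO1 | target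

## Step count and weak points

Total: 14 steps. Longest linear sequence: 9 steps (steps 6–11, then 12–14); the fragment A branch is 5 steps (1–5).

**Step 8 (enantioselective peroxy-Michael).** The ring closure itself is reliable, but catalyst control of the C3 face with a hydroperoxide nucleophile is unproven and the ee may be low. Fallback, setting out from 11 and coming back at 12: give up catalyst control. Cyclise 11 with Et2NH in CF3CH2OH to racemic methyl 2-(6-methoxy-6-methyl-1,2-dioxan-3-yl)acetate F1, then separate the enantiomers by preparative chromatography on a chiral stationary phase. The 3S enantiomer is 12 and enters step 9.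

**Step 10 (methylation of a β-peroxy ester enolate).** The enolate can open the ring by E1cB loss of the peroxide or close to an epoxide before it is methylated, and the anti selectivity is only substrate-controlled. A Michael closure onto the α-methyl enoate is not a way out, because protonation anti to O2 would give the 2,3-syn epimer. Fallback, setting out from 10 and coming back at 16: install the methyl group before any O–O bond exists and close the ring by SN2 displacement.
- Copper-catalysed enantioselective β-borylation of 10 (CuCl, NaOtBu, chiral ferrocenyl bisphosphine, B2pin2, MeOH) gives methyl (3S)-6-methyl-3-(4,4,5,5-tetramethyl-1,3,2-dioxaborolan-2-yl)hept-6-enoate F2.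
- Oxidation with NaBO3·4H2O (retention) gives methyl (3S)-3-hydroxy-6-methylhept-6-enoate F3.
- Fráter–Seebach alkylation of the dianion (LiN(iPr)2 2.2 equiv, MeI) gives the anti product methyl (2S,3S)-3-hydroxy-2,6-dimethylhept-6-enoate F4.
- Mitsunobu tosylation with inversion (Zn(OTs)2, PPh3, DIAD) gives methyl (2S,3R)-2,6-dimethyl-3-[(4-methylbenzenesulfonyl)oxy]hept-6-enoate F5.
- Ozonolysis in CH2Cl2/MeOH at −78 °C, as in step 7, gives methyl (2S,3R)-6-hydroperoxy-6-methoxy-2-methyl-3-[(4-methylbenzenesulfonyl)oxy]heptanoate F6.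
- KOtBu with 18-crown-6 (THF, −40 °C) closes the dioxane by intramolecular SN2 attack of the peroxide anion with inversion at C3, giving methyl (2S)-2-[(3S)-6-methoxy-6-methyl-1,2-dioxan-3-yl]propanoate F7.
- Allylation of F7 under the conditions of step 9 gives 16.

**Step 13 (1,4-hydrogenation next to a peroxide).** Zerovalent chromium under H2 may cleave the O–O bond, and the ring diene could compete for the catalyst.

## Further compounds

F1 | step 8 | racemic methyl 2-(6-methoxy-6-methyl-1,2-dioxan-3-yl)acetate | COC(=O)CC1CCC(C)(OC)OO1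
F2 | step 10 | methyl (3S)-6-methyl-3-(4,4,5,5-tetramethyl-1,3,2-dioxaborolan-2-yl)hept-6-enoate | COC(=O)C[C@@H](B1OC(C)(C)C(C)(C)O1)CCC(C)=C
F3 | step 10 | methyl (3S)-3-hydroxy-6-methylhept-6-enoate | COC(=O)C[C@@H](O)CCC(C)=C
F4 | step 10 | methyl (2S,3S)-3-hydroxy-2,6-dimethylhept-6-enoate | C[C@H](C(=O)OC)[C@@H](O)CCC(C)=C
F5 | step 10 | methyl (2S,3R)-2,6-dimethyl-3-[(4-methylbenzenesulfonyl)oxy]hept-6-enoate | C[C@H](C(=O)OC)[C@H](OS(=O)(=O)c1ccc(C)cc1)CCC(C)=C
F6 | step 10 | methyl (2S,3R)-6-hydroperoxy-6-methoxy-2-methyl-3-[(4-methylbenzenesulfonyl)oxy]heptanoate | C[C@H](C(=O)OC)[C@H](OS(=O)(=O)c1ccc(C)cc1)CCC(C)(OC)OO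
F7 | step 10 | methyl (2S)-2-[(3S)-6-methoxy-6-methyl-1,2-dioxan-3-yl]propanoate | C[C@H](C(=O)OC)[C@@H]1CCC(C)(OC)OO1
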